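**Retrosynthetic overview**
1. Feature: the seven-membered ring C1–C10–C9–C8–C7–C6–C5 of the daucane core, with oxygen at C6 and C10 and the epoxide at C8–C9, maps onto a cyclohepta-1,4-diene (C5=C6 enol ether, C9=C10) whose doubly allylic carbon is the quaternary fusion carbon C1; this is the Cope product of a cis-divinylcyclopropane spanning C5, C1 and C10.
2. Key disconnection: C7–C8 ([3,3] shift) and C5–C1/C5–C10 (carbene addition) lead back to an acyclic (E,E)-dienyl siloxyvinyl diazoketone; the five-membered ring forms first (cyclopropanation), the seven-membered ring second (Cope).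
3. Precursor: C2–C3 is made by alkylating the lithium enolate of the monosilyl enol ether of symmetric 3-diazopentane-2,4-dione with (2E,4E)-2-methylhexa-2,4-dienyl bromide (from crotonaldehyde by Wittig, reduction, bromination); silylating before alkylating means only one enol ether can form.
4. After the key step: isopropyl addition at C4 anti to the C1 methyl, fluoride release of the C6 ketone with C5 equilibrated to the trans fusion, hydroxyl-directed reduction to the 6α-ol, isovaleroylation.
5. C8–C10: α-epoxidation of C9=C10, selenolate opening at C9 and selenoxide syn-elimination through the 8β-hydrogen left by the Cope boat give the 10α allylic alcohol, which directs the 8α,9α-epoxidation before acetylation.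

Key step: step 7

Remark on notation: daucane locants are used throughout; β is the face of the bicycle carrying the C1 methyl, α the opposite face.
Assumption: the sense of enantiofacial induction of Rh2(PTAD)4 (dirhodium tetrakis[(1-adamantyl)(N-phthalimido)acetate]) with this ketone-tethered siloxyvinyl carbene cannot be predicted securely; the route is written for the catalyst enantiomer that delivers the C1 configuration drawn in 12, to be identified from the first run.

**Route**

Step 1
Reactants: 1 (E)-crotonaldehyde; 2 ethyl 2-(triphenylphosphoranylidene)propanoate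
Product: 3 ethyl (2E,4E)-2-methylhexa-2,4-dienoate
Conditions: CH2Cl2, 0 °C → rt
Reagents that add atoms: none
Why: Wittig olefination with a stabilised α-methyl ylide should give the (2E)-trisubstituted alkene while the (4E) alkene of crotonaldehyde is untouched.

Step 2
Reactants: 3 ethyl (2E,4E)-2-methylhexa-2,4-dienoate
Product: 4 (2E,4E)-2-methylhexa-2,4-dien-1-ol
Conditions: iBu2AlH (2.2 equiv), CH2Cl2, −78 → 0 °C; aq. potassium sodium tartrate (KNaC4H4O6) work-up
Reagents that add atoms: none
Why: 1,2-hydride reduction of a conjugated ester by the aluminium hydride gives the allylic alcohol without touching the diene.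

Step 3
Reactants: 4 (2E,4E)-2-methylhexa-2,4-dien-1-ol
Product: 5 (2E,4E)-1-bromo-2-methylhexa-2,4-diene
Conditions: PBr3 (0.4 equiv), Et2O, 0 °C, dark; used at once
Reagents that add atoms: phosphorus tribromide, BrP(Br)Br
Why: SN2 displacement on the phosphite ester of a primary allylic alcohol gives the primary bromide, which is also the thermodynamically preferred conjugated allylic isomer.

Step 4
Reactants: 6 acetylacetone
Product: 7 3-diazopentane-2,4-dione
Conditions: p-ABSA (1.05 equiv), Et3N, MeCN, 0 °C → rt
Reagents that add atoms: 4-acetamidobenzenesulfonyl azide (p-ABSA), CC(=O)Nc1ccc(cc1)S(=O)(=O)N=[N+]=[N-]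
Why: Regitz diazo transfer to an active methylene flanked by two ketones is reliable.

Step 5
Reactants: 7 3-diazopentane-2,4-dione
Product: 8 4-[(tert-butyldimethylsilyl)oxy]-3-diazopent-4-en-2-one
Conditions: tBuMe2SiOTf (1.05 equiv), Et3N (1.3 equiv), CH2Cl2, 0 °C
Reagents that add atoms: tert-butyldimethylsilyl triflate, CC(C)(C)[Si](C)(C)OS(=O)(=O)C(F)(F)F
Why: Soft enolisation and O-silylation of a 2-diazo-1,3-diketone; because 7 is symmetric only one monosilyl enol ether can form, so the siloxyvinyl group (future C6=C7) is fixed before a second enolisable side exists.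

Step 6
Reactants: 8 4-[(tert-butyldimethylsilyl)oxy]-3-diazopent-4-en-2-one; 5 (2E,4E)-1-bromo-2-methylhexa-2,4-diene
Product: 10 (7E,9E)-2-[(tert-butyldimethylsilyl)oxy]-3-diazo-7-methylundeca-1,7,9-trien-4-one, via lithium enolate 9 (not isolated)
Conditions: LiN(SiMe3)2 (1.2 equiv relative to 8), THF, −78 °C; then 5 (0.8 equiv), DMPU, −78 → −30 °C
Reagents that add atoms: lithium hexamethyldisilazide, [Li+].C[Si](C)(C)[N-][Si](C)(C)C (lithium in intermediate 9 only)
Why: Kinetic lithium enolate formation at the only acidic C–H left (the acetyl methyl, future C3; the diazo carbon has no hydrogen and the other acyl group is masked as its silyl enol ether) followed by SN2 C-alkylation with a primary allylic bromide forms C2–C3 with both alkene geometries retained.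

Step 7
Reactants: 10 (7E,9E)-2-[(tert-butyldimethylsilyl)oxy]-3-diazo-7-methylundeca-1,7,9-trien-4-one
Product: 12 hydroazulenone (daucane locants): C4 ketone, C5=C6 tert-butyldimethylsilyl enol ether, C9=C10 alkene, 1β-methyl, 8α-methyl (8β-H), via cis-divinylcyclopropane 11 (not isolated)
Conditions: Rh2(PTAD)4 (1 mol %, its enantiomer chosen for the C1 configuration of 12), hexane, slow addition of 10, −20 °C → rt; then toluene, 90 °C
Reagents that add atoms: none
Why: Loss of dinitrogen at the divalent rhodium centre gives a metal carbene at C5 (ketone acceptor, siloxyvinyl donor) that adds in a concerted, asynchronous [2+1] fashion to the tethered C1=C10 alkene, the closest known reaction type being chiral dirhodium carboxylate-catalysed intramolecular cyclopropanation by a vinyl diazo carbonyl compound followed by divinylcyclopropane–cycloheptadiene (Cope) rearrangement. The five-membered ring closes first, as the bicyclo[3.1.0]hexan-2-one 11, by carbene addition across the γ,δ-alkene of the diazoketone (new bonds C5–C1 and C5–C10); the seven-membered ring then closes by the [3,3] shift through a boat transition state in which C7–C8 forms while the strained C5–C10 bond opens, leaving C5=C6 (enol ether conjugated to C4=O) and C9=C10. C1 is set by the enantiofacial choice of the catalyst at C1=C10, the adamantylglycine-derived phthalimido carboxylate being chosen because this ligand class controls both ketone-substituted and siloxyvinyl-substituted carbenes; C8 is set relative to C1 by the boat geometry, in which the (E)-methyl on C8 points away from the cyclopropane so that the C8 hydrogen ends up cis to the C1 methyl. The cis relationship of the two vinyl groups that the Cope step needs is secured by the stereospecific cyclopropanation and the (E) geometry of C1=C10 (C9 trans to the tether carbon C2), and the preference for a five-membered over a larger ring secures addition at the proximal alkene of the diene. Warming is needed because the C1 methyl lies syn to both vinyl groups and crowds the boat; the cyclopropane stereocentres at C5 and C10 disappear in the rearrangement.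

Step 8
Reactants: 12 hydroazulenone
Product: 13 4β-hydroxy-4α-isopropyl carbinol with C5=C6 silyl enol ether and C9=C10 alkene (1β-methyl, 8α-methyl)
Conditions: iPrMgCl (2 equiv), anhydrous CeCl3 (2 equiv), THF, −78 °C; aq. NH4Cl quench at −78 °C; taken on without chromatography
Reagents that add atoms: isopropylmagnesium chloride, CC(C)[Mg]Cl
Why: 1,2-addition of a CeCl3-activated Grignard reagent (which suppresses enolisation at C3 and β-hydride reduction) to the vinylogous-ester carbonyl should occur on the α face of C4, anti to the C1 methyl that projects over the β face 1,3 to C4, giving the 4β-hydroxy-4α-isopropyl centre; the product is not purified because acid would ionise it to the transposed enone.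

Step 9
Reactants: 13 C4 carbinol silyl enol ether
Product: 14 trans-fused β-hydroxy ketone: 4β-hydroxy-4α-isopropyl-1β,8α-dimethyl-5αH-hydroazul-9-en-6-one (daucane locants)
Conditions: Bu4NF (1.2 equiv), AcOH (1.5 equiv), THF, −20 → 0 °C; then DBU (0.2 equiv), toluene, rt
Reagents that add atoms: none
Why: Acetic acid-buffered fluoride cleavage of the silyl enol ether releases the C6 ketone without acid-promoted loss of the C4 hydroxyl (Stork–Danheiser-type transposition), and the amidine base then equilibrates the epimerisable C5 to the trans-fused isomer (H5 α), expected to be favoured because the isopropyl group is then anti to C6 on the five-membered ring and the 4β-hydroxyl can hydrogen-bond to the C6 carbonyl.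

Step 10
Reactants: 14 trans-fused β-hydroxy ketone
Product: 15 4β,6α-diol: 4α-isopropyl-1β,8α-dimethyl-5αH-hydroazul-9-ene-4β,6α-diol
Conditions: Me4NBH(OAc)3 (5 equiv), MeCN/AcOH (1:1), −30 → 0 °C
Reagents that add atoms: none
Why: Hydroxyl-directed (Evans–Saksena) reduction, in which the C4 hydroxyl exchanges onto boron and delivers hydride through a six-membered transition state to the β face of the C6 carbonyl (the face on which the 4β-oxygen sits), should give the 6α-alcohol, trans to the C5–C4 bond.

Step 11
Reactants: 15 4β,6α-diol
Product: 16 6α-(3-methylbutanoyloxy)-4β-ol with C9=C10 alkene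
Conditions: isovaleryl chloride (1.3 equiv), pyridine, DMAP (0.1 equiv), CH2Cl2, 0 °C → rt
Reagents that add atoms: 3-methylbutanoyl chloride, CC(C)CC(Cl)=O
Why: DMAP-catalysed acylation is selective for the secondary C6 hydroxyl, the tertiary C4 hydroxyl next to the isopropyl group being inert under these conditions.

Step 12
Reactants: 16 6α-isovalerate
Product: 17 9α,10α-epoxide of 16 (8α-methyl, 8β-H retained)
Conditions: mCPBA (1.3 equiv), NaHCO3, CH2Cl2, 0 °C
Reagents that add atoms: 3-chloroperoxybenzoic acid, OOC(=O)c1cccc(Cl)c1
Why: Prilezhaev epoxidation of the only alkene; in the chair of the trans-fused cycloheptene the C1 methyl is axial on the β face of C9=C10 while the α substituents on both allylic carbons (C2 on C1, methyl on C8) are equatorial, so the peracid should add from the α face.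

Step 13
Reactants: 17 9α,10α-epoxide
Product: 18 9β-(phenylselanyl)-10α-ol (6α-isovalerate, 4β-ol, 8α-methyl)
Conditions: (PhSe)2 (0.75 equiv), NaBH4 (1.6 equiv), EtOH, rt → 60 °C
Reagents that add atoms: diphenyl diselenide, c1ccc(cc1)[Se][Se]c1ccccc1
Why: SN2 opening of the epoxide by the soft selenolate with inversion should occur at C9, because the β-face trajectory to C10 is blocked by the adjacent quaternary C1 and its axial methyl, leaving the 10α-hydroxyl in place.

Step 14
Reactants: 18 9β-(phenylselanyl)-10α-ol
Product: 20 allylic alcohol: 6α-isovaleroyloxy-dauc-8-ene-4β,10α-diol, via selenoxide 19 (not isolated)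
Conditions: 30% aq. H2O2 (3 equiv), pyridine (2 equiv), THF, 0 °C → rt
Reagents that add atoms: hydrogen peroxide, OO (oxygen in intermediate 19 only)
Why: Oxidation to the selenoxide and syn-elimination, which runs away from the carbinol carbon and needs a cis β-hydrogen (here the 8β-hydrogen installed by the Cope boat), gives the C8=C9 alkene with the 10α-oxygen untouched; a singlet-oxygen ene reaction would use the same hydrogen but place oxygen on the β face of C10, and hydride reduction of the derived enone would be expected anti to the C1 methyl, which is why this sequence is used.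

Step 15
Reactants: 20 allylic alcohol
Product: 21 8α,9α-epoxy-6α-isovaleroyloxy-daucane-4β,10α-diol
Conditions: VO(acac)2 (5 mol %), tBuOOH (1.5 equiv, decane solution), CH2Cl2, 0 °C → rt
Reagents that add atoms: tert-butyl hydroperoxide, CC(C)(C)OO
Why: Vanadium-catalysed hydroxyl-directed epoxidation of a cyclic secondary allylic alcohol delivers oxygen to the face of C8=C9 syn to the 10α-hydroxyl and so sets the 8α,9α-epoxide.

Step 16
Reactants: 21 epoxy diol
Product: 22 target: 10α-acetoxy-8α,9α-epoxy-4β-hydroxy-6α-(3-methylbutanoyloxy)daucane (1β-methyl, 4α-isopropyl, 5α-H)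
Conditions: Ac2O (3 equiv), pyridine, DMAP (0.1 equiv), CH2Cl2, rt
Reagents that add atoms: acetic anhydride, CC(=O)OC(C)=O
Why: DMAP-catalysed acetylation of the secondary C10 hydroxyl should leave the hindered tertiary C4 hydroxyl and the epoxide untouched.

**Compound list**
1 | (E)-crotonaldehyde | C/C=C/C=O | starting material
2 | ethyl 2-(triphenylphosphoranylidene)propanoate | CCOC(=O)C(C)=P(c1ccccc1)(c1ccccc1)c1ccccc1 | starting material
3 | ethyl (2E,4E)-2-methylhexa-2,4-dienoate | C/C=C/C=C(\C)C(=O)OCC | intermediate
4 | (2E,4E)-2-methylhexa-2,4-dien-1-ol | C/C=C/C=C(\C)CO | intermediate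
5 | (2E,4E)-1-bromo-2-methylhexa-2,4-diene | C/C=C/C=C(\C)CBr | intermediate
6 | acetylacetone | CC(=O)CC(C)=O | starting material
7 | 3-diazopentane-2,4-dione | CC(=O)C(=[N+]=[N-])C(C)=O | intermediate
8 | 4-[(tert-butyldimethylsilyl)oxy]-3-diazopent-4-en-2-one | CC(=O)C(=[N+]=[N-])C(=C)O[Si](C)(C)C(C)(C)C | intermediate
9 | lithium enolate of 8 (formed in the flask) | [Li+].[O-]C(=C)C(=[N+]=[N-])C(=C)O[Si](C)(C)C(C)(C)C | intermediate
10 | (7E,9E)-2-[(tert-butyldimethylsilyl)oxy]-3-diazo-7-methylundeca-1,7,9-trien-4-one (key-step precursor) | C/C=C/C=C(\C)CCC(=O)C(=[N+]=[N-])C(=C)O[Si](C)(C)C(C)(C)C | intermediate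
11 | cis-divinylcyclopropane: bicyclo[3.1.0]hexan-2-one with siloxyvinyl on C5, methyl on C1 and (E)-propenyl on C10, all on the face opposite the five-membered ring (formed in the flask) | O=C1CC[C@]2(C)[C@@H](/C=C/C)[C@]12C(=C)O[Si](C)(C)C(C)(C)C | intermediate
12 | hydroazulenone: C4 ketone, C5=C6 silyl enol ether, C9=C10 alkene, 1β-methyl, 8α-methyl (key-step product) | O=C1CC[C@]2(C)C=C[C@H](C)CC(O[Si](C)(C)C(C)(C)C)=C12 | intermediate
13 | 4β-hydroxy-4α-isopropyl carbinol with C5=C6 silyl enol ether | C1=C[C@H](C)CC(O[Si](C)(C)C(C)(C)C)=C2[C@]1(C)CC[C@@]2(O)C(C)C | intermediate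
14 | trans-fused 4β-hydroxy-4α-isopropyl-5αH-6-ketone | C1=C[C@H](C)CC(=O)[C@@H]2[C@]1(C)CC[C@@]2(O)C(C)C | intermediate
15 | 4β,6α-diol | C1=C[C@H](C)C[C@H](O)[C@@H]2[C@]1(C)CC[C@@]2(O)C(C)C | intermediate
16 | 6α-(3-methylbutanoyloxy)-4β-ol | C1=C[C@H](C)C[C@H](OC(=O)CC(C)C)[C@@H]2[C@]1(C)CC[C@@]2(O)C(C)C | intermediate
17 | 9α,10α-epoxide of 16 | [C@@H]12O[C@@H]1[C@H](C)C[C@H](OC(=O)CC(C)C)[C@@H]1[C@]2(C)CC[C@@]1(O)C(C)C | intermediate
18 | 9β-(phenylselanyl)-10α-ol | O[C@@H]1[C@@H]([Se]c3ccccc3)[C@H](C)C[C@H](OC(=O)CC(C)C)[C@@H]2[C@]1(C)CC[C@@]2(O)C(C)C | intermediate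
19 | selenoxide of 18, either configuration at selenium (formed in the flask) | O[C@@H]1[C@@H]([Se](=O)c3ccccc3)[C@H](C)C[C@H](OC(=O)CC(C)C)[C@@H]2[C@]1(C)CC[C@@]2(O)C(C)C | intermediate
20 | 6α-isovaleroyloxy-dauc-8-ene-4β,10α-diol | O[C@@H]1C=C(C)C[C@H](OC(=O)CC(C)C)[C@@H]2[C@]1(C)CC[C@@]2(O)C(C)C | intermediate
21 | 8α,9α-epoxy-6α-isovaleroyloxy-daucane-4β,10α-diol | O[C@@H]1[C@@H]2O[C@]2(C)C[C@H](OC(=O)CC(C)C)[C@@H]2[C@]1(C)CC[C@@]2(O)C(C)C | intermediate
22 | CNP0137153.1 | CC(=O)O[C@@H]1[C@@H]2O[C@]2(C)C[C@H](OC(=O)CC(C)C)[C@@H]2[C@]1(C)CC[C@@]2(O)C(C)C | target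

**Step count**
Total: 16 steps. Longest linear sequence: 14 steps (steps 1–3, then 6–16).

**Steps most likely to fail**

Step 7. The cyclopropanation of the trisubstituted alkene by the ketone-substituted carbene may proceed with poor enantiofacial discrimination, eroding optical purity, even if the cascade itself runs. The fallback sets out from 10 and comes back at 15. Compound 10 would be cyclised with achiral Rh2(OAc)4 under the same temperature regime to give 12 as the racemate, which would be carried through steps 8 to 10 unchanged to racemic 15. Steglich esterification of the 6α-hydroxyl with (S)-2-methoxy-2-phenylacetic acid (DCC, DMAP, CH2Cl2) should give two diastereomeric esters, the (S)-2-methoxy-2-phenylacetate of 15 F1 and the (S)-2-methoxy-2-phenylacetate of the enantiomer of 15 F2, to be separated by chromatography or crystallisation. LiOH in THF/H2O would then cleave F1 and return enantiopure 15, at the cost of half the material.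

Step 9. Protonation at C5 may occur from the β face, and equilibration to the trans fusion may be incomplete or accompanied by retro-aldol opening of the five-membered ring or dehydration of the tertiary aldol. The fallback sets out from 13 and comes back at 14. Treatment of 13 with KN(SiMe3)2 (THF, −78 → −20 °C) should move the silyl group from the enol oxygen to the C4 alkoxide by 1,5 oxygen-to-oxygen migration. Protonation of the resulting C6 enolate with AcOH would give the silyl-protected ketone, 4β-[(tert-butyldimethylsilyl)oxy]-4α-isopropyl-5αH-6-ketone F3. With no free aldol hydroxyl, C5 can be equilibrated with DBU or NaOMe/MeOH without ring opening, and HF·pyridine in THF would then remove the tertiary silyl ether to give 14.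

Step 6. Proton transfer between product and enolate may cause over-alkylation, or the diazo enolate may decompose before C-alkylation. The fallback sets out from 5 and 6 and comes back at 10. The dianion of acetylacetone (NaH, then nBuLi, THF, 0 °C) would be alkylated at the terminal methyl with 5 to give (7E,9E)-7-methylundeca-7,9-diene-2,4-dione F4. Diazo transfer (p-ABSA, Et3N, MeCN) would give (7E,9E)-3-diazo-7-methylundeca-7,9-diene-2,4-dione F5. Kinetic deprotonation at the methyl group with LiN(SiMe3)2 and trapping with tBuMe2SiCl at −78 °C should then give 10, to be separated from the minor regioisomeric enol ether on deactivated silica.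

**Further compounds**
F1 | step 7 | (S)-2-methoxy-2-phenylacetate of 15 at the 6α-oxygen | C1=C[C@H](C)C[C@H](OC(=O)[C@@H](OC)c3ccccc3)[C@@H]2[C@]1(C)CC[C@@]2(O)C(C)C
F2 | step 7 | (S)-2-methoxy-2-phenylacetate of the enantiomer of 15 | C1=C[C@@H](C)C[C@@H](OC(=O)[C@@H](OC)c3ccccc3)[C@H]2[C@@]1(C)CC[C@]2(O)C(C)C
F3 | step 9 | 4β-[(tert-butyldimethylsilyl)oxy]-4α-isopropyl-1β,8α-dimethyl-5αH-hydroazul-9-en-6-one | C1=C[C@H](C)CC(=O)[C@@H]2[C@]1(C)CC[C@@]2(O[Si](C)(C)C(C)(C)C)C(C)C
F4 | step 6 | (7E,9E)-7-methylundeca-7,9-diene-2,4-dione | CC(=O)CC(=O)CC/C(C)=C/C=C/C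
F5 | step 6 | (7E,9E)-3-diazo-7-methylundeca-7,9-diene-2,4-dione | CC(=O)C(=[N+]=[N-])C(=O)CC/C(C)=C/C=C/C
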